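In this closed, stirred vessel, solid substrate dissolves into starting material and the catalyst round turns that into product, so anyone repeating the run is watching two steps in series.

| setting | ochre | teal | flask |
|---|---|---|---|
| solid substrate | 0.90 M | 1.8 M | 1.8 M |
| partner | 1.8 M | 1.8 M | 1.80 M |
| free catalyst | 1.7 mM | 3.4 mM | 1.7 mM |
| remark | run made earlier | run made earlier |  |
| time |  |  | 3.0 d |

| run | time / d | product / % | starting material / % | solid substrate / % |
|---|---|---|---|---|
| ochre | 0.500 | 1 | 5 | 92 |
| ochre | 1.04 | 5 | 8 | 87 |
| ochre | 1.25 | 7 | 9 | 83 |
| ochre | 2.08 | 12 | 8 | 78 |
| ochre | 2.50 | 16 | 8 | 73 |
| teal | 0.500 | 1 | 2 | 96 |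
| teal | 1.04 | 4 | 2 | 93 |
| teal | 1.25 | 5 | 4 | 91 |
| teal | 2.08 | 9 | 6 | 86 |
| teal | 2.50 | 12 | 2 | 83 |

(readings scatter by 1.5 percentage points)

- percent here means solid substrate units held: one idle complex counts as two
- solid substrate is a solid; its amount is given per volume of the solution
- what may be going on: starting material + catalyst intermediate D <-> idle complex; catalyst intermediate A -> catalyst intermediate B; solid substrate <-> starting material; catalyst intermediate D <-> free catalyst + product; starting material + free catalyst <-> catalyst intermediate A; catalyst intermediate C <-> catalyst intermediate D; partner + catalyst intermediate B -> catalyst intermediate C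
- at the start none of the solid substrate is in solution
- starting material means what is dissolved; the solid is not counted in it

- zeta: doubling the amount of partner, all else as stated
- epsilon: doubling the dissolution coefficient of the solid substrate, all else as stated
- theta: doubling the solubility of the solid substrate, all else as stated
- alpha: doubling the amount of free catalyst, all else as stated

1. amount of product at 3.0 d, in percent of the solid substrate charged
2. concentration of starting material in solution at 8.0 h, in percent of saturation
3. the change that raises the amount of product at 3.0 d, in percent of the solid substrate charged most ("none" if none brings more than 2 percentage points) (zeta / epsilon / theta / alpha / none)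
4. amount of product at 3.0 d, in percent of the solid substrate charged, after theta

Past the early lag, the readings of c(product) climb in ochre at 0.0678 M/d, and in teal, with twice the catalyst and twice the solid substrate, at 0.0986 M/d. Two chemists read these rates differently.

The first takes the catalyst round as the rate-limiting step, with a rate proportional to catalyst. The flask has half of teal's catalyst, so she halves teal's rate, keeps ochre's lag of 0.376 d, and gets 7.19%. She puts ochre's excess over that halved rate down to the scatter of 1.5 percentage points.

The second takes the ratio of 1.45 as real and solves both ends. At high catalyst she counts a dissolving term, at low catalyst a catalyst term, and she joins the ends by adding them. Her quantity is the charge-turnover time W, the flask's charge divided by the straight-stretch rate, 26.5 d at ochre's catalyst; it is a dissolving term plus a term inverse in catalyst. The two runs give 16.6 d for the catalyst term at 1.7 mM and 9.95 d for the dissolving term.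

The solid loss read at 0.500 d matched in the two runs, 0.0720 M, so she takes the molar rate as independent of the solid charge. By her reckoning the flask, with ochre's catalyst, then reaches 9.88%. In her reckoning doubling solubility halves both terms, leaving W lower than doubling catalyst or dissolution coefficient would, so she names theta, at about 19.8%.

The forecast says 10%, 35%, theta and 18%: “The flask should follow ochre in molarity”.

The flask gives 9.86%, above the first chemist's figure and close to the second's 9.88%; at 8.0 h its c(starting material) stands at 17.0% of saturation, and theta is the best change, giving 18.3%. At 1.50 d, c(starting material) in the flask is 39.6% of saturation, the level to watch. Carried on to 6.00 d, W gives 21.2%, and the flask holds 21.6%.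

    starting material + catalyst intermediate D ⇌ idle complex, settled at all times (K = 0.450 /M)
    catalyst intermediate A → catalyst intermediate B (k = 2.70 /min)
    solid substrate ⇌ starting material, rate k3*(cs3 - [starting material]) while solid is left; crystals form when [starting material] > cs3 (solubility = 0.220 M, k = 4.50 × 10⁻⁴ /min)
    catalyst intermediate D ⇌ free catalyst + product (K = 1.80 M, k = 1.30 /min)
    starting material + free catalyst ⇌ catalyst intermediate A (K = 0.550 /M, k = 0.470 /M/min)
    catalyst intermediate C ⇌ catalyst intermediate D (K = 1.80, k = 11.0 /min)
    partner + catalyst intermediate B → catalyst intermediate C (k = 15.0 /M/min)

The first chemist's view comes nearer in a neighbour flask charged with less catalyst, 4.2 × 10⁻⁴ M: there W becomes 77.1 d, of which the catalyst term is 87.1%, and with ochre's lag that predicts 3.40%. That neighbour gives 3.49%.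

(The data come from a simulation for substances that don't exist; noise was put on by code.)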